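## Retrosynthetic overview

1. Target 14 comes from dihydronaphthalene 12 by Weinreb amide → aldehyde reduction and global desilylation.
2. 12 comes from open-chain (E)-acrylamide 11 by closing the C4–C4a bond: a light-driven Ni coupling of the dimethoxybenzyl C–H with the tethered aryl bromide, which sets C4 trans to C3.
3. 11 comes from (E)-arylidene lactone 10 by Weinreb ring-opening and silylation; 10 comes from aldol condensation of lactone 9 with bromo-aldehyde 3 (vanillin, directed ortho-metalation).
4. 9 comes from cyclopropane-fused lactone 6 by aryl-Grignard opening and decarboxylation; 6 comes from (R)-epichlorohydrin and diethyl malonate, which supplies C3.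
5. Ring order: both benzene rings are bought; the cyclopropane and lactone are temporary (the lactone is opened in step 7); the carbocycle is the only skeletal ring formed, and it is formed last.

Assumption: the target is the trans (3R,4S) isomer as encoded in the SMILES. Naphthalene-2-carbaldehyde numbering is used throughout (C2 CHO, C3 CH2OH, C4 aryl, C5 OMe, C6 OH).

## Route

**Step 1**
Reactants: 1, vanillin (4-hydroxy-3-methoxybenzaldehyde)
Product: 2, 3-methoxy-4-[(triisopropylsilyl)oxy]benzaldehyde
Conditions: TIPSCl, imidazole, DMF, rt
Reagents that add atoms: triisopropylsilyl chloride, CC(C)[Si](Cl)(C(C)C)C(C)C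
Why: Standard phenol silylation; the bulky, non-directing TIPS ether tolerates n-BuLi and every later step and is removed together with the TBS group at the end.

**Step 2**
Reactants: 2
Product: 3, 2-bromo-3-methoxy-4-[(triisopropylsilyl)oxy]benzaldehyde
Conditions: LiN(Me)CH2CH2NMe2, THF, −20 °C; n-BuLi (3 equiv), −20 °C; BrCCl2CCl2Br, −78 °C → rt; aq. NH4Cl
Reagents that add atoms: 1,2-dibromo-1,1,2,2-tetrachloroethane, BrC(Cl)(Cl)C(Cl)(Cl)Br (delivers Br)
Why: Comins-type directed ortho-metalation, in which the in situ α-amino alkoxide and the 3-OMe group cooperatively direct lithiation to C2, followed by electrophilic bromination and release of the aldehyde on work-up.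

**Step 3**
Reactants: 4, (R)-epichlorohydrin; 5, diethyl malonate
Product: 6, ethyl (1S,5R)-2-oxo-3-oxabicyclo[3.1.0]hexane-1-carboxylate
Conditions: NaOEt, EtOH, 0 °C → reflux
Reagents that add atoms: none
Why: Malonate opens the epoxide terminus, the alkoxide re-closes an epoxide by displacing chloride, and intramolecular 3-exo-tet alkylation (inversion at the bought stereocentre) then lactonisation gives the cis-fused lactone; C5 comes from epichlorohydrin and C1 is fixed by the ring fusion.

**Step 4**
Reactants: 6; 7, 3,4-dimethoxyphenylmagnesium bromide (commercial THF solution)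
Product: 8, ethyl (3S,4R)-4-[(3,4-dimethoxyphenyl)methyl]-2-oxooxolane-3-carboxylate
Conditions: CuI (20 mol %), THF, −30 → 0 °C; aq. NH4Cl
Reagents that add atoms: none
Why: Cu-catalysed homoconjugate (SN2-type) opening of the doubly activated cyclopropane at its CH2 carbon leaves the bought stereocentre untouched (it becomes C4, R), and the epimerisable C3 settles trans.

**Step 5**
Reactants: 8
Product: 9, (4R)-4-[(3,4-dimethoxyphenyl)methyl]oxolan-2-one
Conditions: LiCl, DMSO–H2O, 140 °C
Reagents that add atoms: none
Why: Krapcho dealkoxycarbonylation of the malonate-type ester; the C4 stereocentre is not acidic and is retained.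

**Step 6**
Reactants: 9; 3
Product: 10, (3E,4R)-3-{[2-bromo-3-methoxy-4-(triisopropylsilyloxy)phenyl]methylidene}-4-[(3,4-dimethoxyphenyl)methyl]oxolan-2-one
Conditions: LiHMDS, THF, −78 °C; 3; Ac2O, −78 → 0 °C; DBU, rt
Reagents that add atoms: none
Why: One-pot aldol addition, acetylation and E1cB elimination gives the thermodynamic (E)-arylidene lactone (aryl anti to C=O), which places the bromoarene cis to the C4 side chain; C4 is untouched.

**Step 7**
Reactants: 10
Product: 11, (2E)-3-[2-bromo-3-methoxy-4-(triisopropylsilyloxy)phenyl]-2-[(2R)-1-(tert-butyldimethylsilyloxy)-3-(3,4-dimethoxyphenyl)propan-2-yl]-N-methoxy-N-methylprop-2-enamide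
Conditions: MeNH(OMe)·HCl, AlMe3, CH2Cl2, 0 °C → rt; then crude + TBSOTf, 2,6-lutidine, CH2Cl2, 0 °C (telescoped)
Reagents that add atoms: N,O-dimethylhydroxylamine hydrochloride, CNOC.Cl; tert-butyldimethylsilyl triflate, CC(C)(C)[Si](C)(C)OS(=O)(=O)C(F)(F)F
Why: Weinreb aminolysis of the lactone with immediate silylation (which prevents relactonisation) frees the CH2O arm, because a fused lactone would hold that arm in the ring plane and force the C4 aryl group into the 5-OMe group during ring closure; alkene geometry and the stereocentre are unchanged.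

**Step 8**
Reactants: 11
Product: 12, (3R,4S)-3-{[(tert-butyldimethylsilyl)oxy]methyl}-4-(3,4-dimethoxyphenyl)-N,5-dimethoxy-N-methyl-6-[(triisopropylsilyl)oxy]-3,4-dihydronaphthalene-2-carboxamide
Conditions: 4CzIPN (3 mol %), NiBr2·dme (10 mol %), dtbbpy (12 mol %), 2,6-lutidine (2 equiv), degassed MeCN (0.01 M), 450 nm LEDs, 25 °C
Reagents that add atoms: none
Why: Proposed new method: excited 4CzIPN (E* ≈ +1.4 V) oxidises only the most electron-rich arene (the 3,4-dimethoxybenzyl ring) and lutidine deprotonates the radical cation at its single benzylic CH2, giving the C4 radical without any free H-abstractor (so the allylic C3–H, OCH2 and N-Me groups are spared); Ni captures the radical, oxidatively adds the tethered C–Br bond and reductively eliminates to form C4–C4a, while reduced 4CzIPN returns Ni(I) to Ni(0), so the process is redox-neutral and self-limiting (the C–Br bond is the only oxidant); C4 is set trans to C3 because the closing half-chair puts CH2OTBS pseudoaxial (A1,2 strain with the C2 carboxamide) and the aryl group pseudoaxial on the opposite face (peri strain with 5-OMe), and reversible Ni–benzyl homolysis lets this lower pathway dominate; the closest known reaction type is intermolecular Ni/photoredox benzylic C(sp3)–H arylation with aryl bromides, here proposed as a diastereoselective ring closure triggered by arene radical-cation deprotonation.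

**Step 9**
Reactants: 12
Product: 13, (3R,4S)-3-{[(tert-butyldimethylsilyl)oxy]methyl}-4-(3,4-dimethoxyphenyl)-5-methoxy-6-[(triisopropylsilyl)oxy]-3,4-dihydronaphthalene-2-carbaldehyde
Conditions: DIBAL-H, THF, −78 °C; Rochelle salt
Reagents that add atoms: none
Why: Weinreb amide reduction stops at the aldehyde through the stable chelated tetrahedral intermediate (1,2-reduction of the unsaturated amide), and the silyl ethers and both stereocentres are inert.

**Step 10**
Reactants: 13
Product: 14, vitekwangin B, (3R,4S)-4-(3,4-dimethoxyphenyl)-6-hydroxy-3-(hydroxymethyl)-5-methoxy-3,4-dihydronaphthalene-2-carbaldehyde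
Conditions: TBAF, AcOH, THF, 0 °C → rt
Reagents that add atoms: none
Why: Buffered fluoride desilylation removes the aryl TIPS and primary TBS ethers in one operation without epimerising C3 or C4 or disturbing the enal.

## Compound list

1 | vanillin | O=Cc1ccc(O)c(OC)c1 | starting material
2 | 3-methoxy-4-[(triisopropylsilyl)oxy]benzaldehyde | O=Cc1ccc(O[Si](C(C)C)(C(C)C)C(C)C)c(OC)c1 | intermediate
3 | 2-bromo-3-methoxy-4-[(triisopropylsilyl)oxy]benzaldehyde | O=Cc1ccc(O[Si](C(C)C)(C(C)C)C(C)C)c(OC)c1Br | intermediate
4 | (R)-epichlorohydrin | ClC[C@H]1CO1 | starting material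
5 | diethyl malonate | CCOC(=O)CC(=O)OCC | starting material
6 | ethyl (1S,5R)-2-oxo-3-oxabicyclo[3.1.0]hexane-1-carboxylate | CCOC(=O)[C@]12C[C@H]1COC2=O | intermediate
7 | 3,4-dimethoxyphenylmagnesium bromide | COc1ccc([Mg]Br)cc1OC | starting material
8 | ethyl (3S,4R)-4-[(3,4-dimethoxyphenyl)methyl]-2-oxooxolane-3-carboxylate | CCOC(=O)[C@H]1C(=O)OC[C@@H]1Cc1ccc(OC)c(OC)c1 | intermediate
9 | (4R)-4-[(3,4-dimethoxyphenyl)methyl]oxolan-2-one | O=C1C[C@@H](Cc2ccc(OC)c(OC)c2)CO1 | intermediate
10 | (3E,4R)-3-{[2-bromo-3-methoxy-4-(triisopropylsilyloxy)phenyl]methylidene}-4-[(3,4-dimethoxyphenyl)methyl]oxolan-2-one | O=C1OC[C@H](Cc2ccc(OC)c(OC)c2)/C1=C\c1ccc(O[Si](C(C)C)(C(C)C)C(C)C)c(OC)c1Br | intermediate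
11 | (2E)-3-[2-bromo-3-methoxy-4-(triisopropylsilyloxy)phenyl]-2-[(2R)-1-(tert-butyldimethylsilyloxy)-3-(3,4-dimethoxyphenyl)propan-2-yl]-N-methoxy-N-methylprop-2-enamide | CON(C)C(=O)/C(=C/c1ccc(O[Si](C(C)C)(C(C)C)C(C)C)c(OC)c1Br)[C@H](CO[Si](C)(C)C(C)(C)C)Cc1ccc(OC)c(OC)c1 | intermediate
12 | (3R,4S)-3-{[(tert-butyldimethylsilyl)oxy]methyl}-4-(3,4-dimethoxyphenyl)-N,5-dimethoxy-N-methyl-6-[(triisopropylsilyl)oxy]-3,4-dihydronaphthalene-2-carboxamide | COc1ccc([C@H]2c3c(ccc(O[Si](C(C)C)(C(C)C)C(C)C)c3OC)C=C(C(=O)N(C)OC)[C@@H]2CO[Si](C)(C)C(C)(C)C)cc1OC | intermediate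
13 | (3R,4S)-3-{[(tert-butyldimethylsilyl)oxy]methyl}-4-(3,4-dimethoxyphenyl)-5-methoxy-6-[(triisopropylsilyl)oxy]-3,4-dihydronaphthalene-2-carbaldehyde | COc1ccc([C@H]2c3c(ccc(O[Si](C(C)C)(C(C)C)C(C)C)c3OC)C=C(C=O)[C@@H]2CO[Si](C)(C)C(C)(C)C)cc1OC | intermediate
14 | vitekwangin B, (3R,4S)-4-(3,4-dimethoxyphenyl)-6-hydroxy-3-(hydroxymethyl)-5-methoxy-3,4-dihydronaphthalene-2-carbaldehyde | COc1ccc([C@H]2c3c(ccc(O)c3OC)C=C(C=O)[C@@H]2CO)cc1OC | target

## Summary

Total steps: 10. Longest linear sequence: 8 (steps 3–10; the aldehyde branch, steps 1–2, joins at step 6).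

Steps most likely to fail:

1. **Step 8 (proposed new ring closure).** Risks are slow oxidative addition at the di-ortho-substituted bromide, photosensitised E/Z isomerisation (only the E isomer can close), benzyl-radical dimerisation, and over-oxidation to the arylnaphthalene on prolonged irradiation. Fallback with known chemistry: switch to a cationic closure with bromine as a blocking group. Build the analogue of 11 from commercial 6-bromovanillin (Br occupies the normally preferred position para to OMe), then cyclise by DDQ/TFA benzylic-cation Friedel–Crafts, the established oxidative cyclisation of dibenzyl lignans, which can then only attack the ortho position flanked by OMe. Remove Br by Pd-catalysed formate hydrodebromination and continue with steps 9–10; this needs acid-stable O-protection in place of the silyl ethers.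

2. **Step 2 (ortho-lithiation/bromination).** Risks are lithiation at C6 or C5 instead of C2 and consumption of the bromine source by excess n-BuLi. Fallback: start from commercial 2-bromo-3,4-dimethoxybenzaldehyde, cleave the methyl ether para to the formyl group by nucleophilic demethylation (LiCl, DMF, reflux), then silylate as in step 1.

3. **Step 7 (aminolysis of the hindered, conjugated lactone; relactonisation before silylation).** Fallback: reduce 10 with excess DIBAL-H to the 1,4-diol and bis-silylate it, then run the ring closure on that substrate. After global desilylation, the enal is formed by chemoselective MnO2 oxidation of the allylic alcohol in the presence of the saturated primary alcohol.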